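Readings and results were computed with made-up constants, and the scatter is random.

The easy step is the clock. In the oak run, product reads 83.7% at 3.00 h, and the new flask stands for 8.0 d, far longer, so this reckoning counts free base, taken as the limiting reagent, rather than rates.

all flasks: electrophile 0.050 M
- oak: free base 0.11 M; protonated nucleophile 0.090 M; protic impurity 0.010 M; run made earlier
- flask: protonated nucleophile 0.0900 M; protic impurity 0.0100 M; time 8.0 d

oak run (percent of the electrophile charged): time / h: product / % = 3.00: 83.7; 6.00: 91.5; 10.0: 95.5; 12.0: 96.2; 15.0: 95.2; 20.0: 96.9

(scatter of a reading: 1 percentage point)

- the amount of free base is what is sought; it is there from the start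

1. the concentration of free base at which the part of the electrophile that has reacted at 8.0 d is just 70%, in M

The reckoning made here keeps a ledger of free base. This reckoning takes each electrophile that reacts to cost two free base: one to strip a protonated nucleophile and one to take up the acid released. For the 0.050 M of electrophile charged, that comes to 0.100 M, the base price of the whole charge. The oak run stands beside this price: its 0.11 M of free base, less 0.010 M booked for the protic impurity, leaves 0.100 M, equal to the price, and its product reads 96.9% at 20.0 h.

In the new flask, 0.0350 M of electrophile has to react, so the first entry is 0.0700 M. The protic impurity is the correction, smaller than that entry, and the ledger books it at its full charge of 0.0100 M. The books close at 0.0800 M.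

The forecast gives the same figure, 0.08 M, with a range from 0.077 M to 0.084 M, on the ground that “the reaction stops only when the base runs out”.

The flask needs 0.0707 M, less than the low end of the forecast's range, though the forecast still counts as right within the tolerance set for it, and the flask runs on this scheme:

    nucleophile ⇌ dormant form (K = 1.26, k = 1.52 × 10⁻⁵ /s)
    nucleophile + protic impurity → quenched reagent (k = 4.71 × 10⁻⁴ /M/s)
    electrophile + nucleophile ⇌ acid set free + product (K = 13.5, k = 0.00582 /M/s)
    nucleophile + acid set free ⇌ protonated nucleophile, settled at all times (K = 1.53 × 10⁵ /M)
    acid set free + free base ⇌ salt of the base, settled at all times (K = 1.24 × 10⁶ /M)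

With that charge of free base, the electrophile used stands at 69.1% after 0.800 d, when 0.0687% of the charged free base is still free, and at 68.8% after 24.0 d. Taking the price of 0.0700 M from 0.0707 M leaves 7.41 × 10⁻⁴ M for the correction, less than the 0.0100 M of protic impurity charged.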